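The route rests on cutting ring C, the piperazine, at N1–C6 and N4–C3. These two bonds join the nitrogen of one tyrosine-derived unit to the former carbonyl carbon of the other, while C2 and C5 are the untouched α-carbons of two L-amino acids. A single hydrogenation should free two α-amino aldehydes, let them condense head-to-tail and reduce both C=N bonds, closing the 14-membered cyclophane and ring C together. The precursor is an L,L-isodityrosine-type diaryl ether carrying two N-Cbz aldehyde termini and a benzyl ether on the ring A phenol, assembled by Chan–Lam coupling. Formylation of ring A and guanine annulation finish the target.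

Key step: step 8

Labels: ring A is the trisubstituted phenol ring (from 3-iodotyrosine), ring B the para-phenylene ring (from tyrosine), ring C the piperazine. In ring C, N1 and C2 (ring B arm) and C3 come from the ring B residue; N4, C5 (ring A arm) and C6 come from the ring A residue.

Assumption: in step 8 the aryl benzyl ether is taken to cleave together with the two carbamates, so 10 and 11 are drawn as free phenols; if the ether lags behind, the same sequence runs on the O-benzyl compounds and still ends at 12.

Remark: 15 is bought as its sulfate salt and set free in the flask.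

Step 1
Reactants: 1 3-iodo-L-tyrosine
Product: 2 N-Cbz-3-iodo-L-tyrosine
Conditions: Cbz-OSu, NaHCO3, acetone/H2O, 0 °C to rt
Reagents that add atoms: N-(benzyloxycarbonyloxy)succinimide, O=C(OCc1ccccc1)ON1C(=O)CCC1=O
Why: Carbamate formation with a succinimidyl carbonate acylates the amine and leaves the iodophenol free, so no O-acyl by-product has to be removed, and the α-centre is not involved.

Step 2
Reactants: 2 N-Cbz-3-iodo-L-tyrosine
Product: 3 benzyl N-Cbz-O-benzyl-3-iodo-L-tyrosinate
Conditions: BnBr (2.3 equiv), K2CO3, DMF, rt
Reagents that add atoms: benzyl bromide, BrCc1ccccc1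
Why: Double SN2 O-alkylation (Williamson ether synthesis on the phenoxide, alkylation of the carboxylate) installs ether and ester in one operation; carbonate does not deprotonate the urethane N–H and a urethane-protected α-centre does not epimerise at room temperature.

Step 3
Reactants: 3 benzyl N-Cbz-O-benzyl-3-iodo-L-tyrosinate
Product: 4 benzyl N-Cbz-O-benzyl-3-(pinacolatoboryl)-L-tyrosinate
Conditions: B2pin2, Pd(dppf)Cl2 (cat.), KOAc, DMSO, 80 °C
Reagents that add atoms: bis(pinacolato)diboron, CC1(C)OB(OC1(C)C)B1OC(C)(C)C(C)(C)O1
Why: Miyaura borylation, in which zerovalent palladium inserts into the aryl C–I bond and acetate-assisted transmetallation with B2pin2 gives the boronate; benzyl ester, benzyl ether and carbamate are inert to this weak base.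

Step 4
Reactants: 4 benzyl N-Cbz-O-benzyl-3-(pinacolatoboryl)-L-tyrosinate
Product: 5 benzyl N-Cbz-O-benzyl-3-borono-L-tyrosinate
Conditions: NaIO4, NH4OAc, acetone/H2O, rt
Reagents that add atoms: water, O
Why: Periodate glycol cleavage destroys the pinacol released in the hydrolysis equilibrium and so drives the ester to the free boronic acid, the form that couples reliably in the next step, without touching ester, ether or carbamate.

Step 5
Reactants: 5 benzyl N-Cbz-O-benzyl-3-borono-L-tyrosinate; 6 N-Cbz-L-tyrosine methyl ester (2 equiv)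
Product: 7 protected L,L-isodityrosine diester
Conditions: Cu(OAc)2 (1 equiv, reoxidised by air), pyridine, 4 Å MS, CH2Cl2, air, rt
Reagents that add atoms: none
Why: Chan–Lam O-arylation (transmetallation of the boronic acid to copper, binding of the phenoxide of 6, reductive elimination from trivalent copper) forms the diaryl ether at room temperature with a weak base, so neither α-centre is at risk and the carbamate N–H groups, far poorer nucleophiles than the phenol, stay untouched.

Step 6
Reactants: 7 protected L,L-isodityrosine diester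
Product: 8 bis(N-Cbz amino alcohol) diol
Conditions: LiBH4, THF/MeOH, 0 °C to rt
Reagents that add atoms: none
Why: Borohydride reduction of esters, in which LiBH4 takes the methyl and the benzyl ester to primary alcohols but leaves the carbamates, under conditions too weakly basic to epimerise the α-centres.

Step 7
Reactants: 8 bis(N-Cbz amino alcohol) diol
Product: 9 bis(N-Cbz-L-α-amino aldehyde) O-benzyl ether
Conditions: Dess–Martin periodinane (2.4 equiv), wet CH2Cl2, 0 °C to rt; crude product used at once
Reagents that add atoms: none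
Why: Dess–Martin oxidation gives N-urethane α-amino aldehydes under neutral, non-enolising conditions, which is why reduction–oxidation is preferred to partial reduction of two esters; 9 should be taken on without chromatography.

Step 8
Reactants: 9 bis(N-Cbz-L-α-amino aldehyde) O-benzyl ether
Product: 12 piperazinomycin, via free bis(α-amino aldehyde) 10 (not isolated), via bridged 2,5-dihydropyrazine 11 (not isolated)
Conditions: H2 (1 atm), 10% Pd/C, AcOH (4 equiv), EtOH/THF, syringe-pump addition of 9 (final about 1 mM), rt; then H2 (4 atm), rt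
Reagents that add atoms: none
Why: Proposed new method: hydrogenolysis of the two carbamates (and the benzyl ether) frees two α-amino aldehyde units, and since no amine can reach its own carbonyl, each must condense with the aldehyde of the other residue, first by 14-exo-trig addition–dehydration to the macrocyclic imine and then by transannular 6-exo-trig addition–dehydration to the 2,5-dihydropyrazine, whose C=N bonds (or each one as it forms) are hydrogenated on the same catalyst to give N1–C6 and N4–C3. The closest known reaction type is the intermolecular cyclodimerisation of α-amino aldehydes released from N-Cbz precursors to 2,5-dihydropyrazines and their reduction to 2,5-disubstituted piperazines, together with macrocyclisation by intramolecular reductive amination; the new element is that both partners sit on one diaryl ether tether. No stereocentre is created: C2 and C5 are the α-carbons of the two L-residues, stay sp3 throughout and, both being S, are cis, the only arrangement the tether can bridge, so an epimerised chain cannot close and should be lost as oligomer, not carried on as a diastereomer of 12. Ring closure must win over oligomerisation, which slow addition into a dilute catalyst suspension and the reversibility of hemiaminal and imine formation ahead of the slower hydrogenation should secure. Retention at C2 and C5 requires C=N reduction to outpace imine–enamine tautomerisation, which acetic acid (iminium formation) and a high catalyst loading under hydrogen favour, while aromatisation to a pyrazine, the usual fate of dihydropyrazines, is disfavoured because a flat pyrazine cannot be spanned by this short tether.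

Step 9
Reactants: 12 piperazinomycin
Product: 13 N,N'-di-Boc-piperazinomycin
Conditions: Boc2O (2.2 equiv), Et3N, MeOH/CH2Cl2, rt
Reagents that add atoms: di-tert-butyl dicarbonate, CC(C)(C)OC(=O)OC(=O)OC(C)(C)C
Why: Carbamate formation with Boc2O is chemoselective for the two secondary amines over the phenol in methanol without an acylation catalyst, and both N–H groups must be masked before formaldehyde and an aryl aldehyde are brought in.

Step 10
Reactants: 13 N,N'-di-Boc-piperazinomycin
Product: 14 N,N'-di-Boc-piperazinomycin ring A carbaldehyde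
Conditions: MgCl2, Et3N, (CH2O)n, MeCN, reflux
Reagents that add atoms: paraformaldehyde (formaldehyde), C=O
Why: Magnesium-mediated ortho-formylation of phenols (Casnati–Skattebøl reaction), in which the magnesium phenoxide delivers formaldehyde to the only free ortho carbon of ring A and a second formaldehyde oxidises the benzylic alkoxide by hydride transfer; ring B is not a phenol and the Boc groups tolerate Et3N/MgCl2.

Step 11
Reactants: 14 N,N'-di-Boc-piperazinomycin ring A carbaldehyde; 15 2,5,6-triaminopyrimidin-4(3H)-one
Product: 17 N,N'-di-Boc-guanipiperazine A, via Schiff base 16 (not isolated)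
Conditions: 15 as sulfate salt, NaOAc, Na2S2O5 (promoter), DMSO/H2O, 100 °C, air
Reagents that add atoms: none
Why: Aldehyde variant of the Traube purine synthesis, in which the 5-amino group (the most nucleophilic of 15) forms the Schiff base, the 6-amino group adds to it and the 7,8-dihydropurine is dehydrogenated by air, with bisulfite promoting the condensation and shielding the electron-rich triamine; the fully substituted phenol ring and the carbamates should not be oxidised.

Step 12
Reactants: 17 N,N'-di-Boc-guanipiperazine A
Product: 18 guanipiperazine A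
Conditions: TFA/CH2Cl2 (1:3), 0 °C to rt; aq. NH3 work-up
Reagents that add atoms: none
Why: Acidolysis of the two tert-butyl carbamates (loss of the tert-butyl cation, then decarboxylation) frees N1 and N4; guanine, diaryl ether and both stereocentres are stable to TFA at room temperature and ring A has no free ortho or para carbon for tert-butylation.

Compound list
1 | 3-iodo-L-tyrosine | N[C@@H](Cc1ccc(O)c(I)c1)C(=O)O | starting material
2 | N-Cbz-3-iodo-L-tyrosine | OC(=O)[C@H](Cc1ccc(O)c(I)c1)NC(=O)OCc1ccccc1 | intermediate
3 | benzyl N-Cbz-O-benzyl-3-iodo-L-tyrosinate | O=C(OCc1ccccc1)[C@H](Cc1ccc(OCc2ccccc2)c(I)c1)NC(=O)OCc1ccccc1 | intermediate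
4 | benzyl N-Cbz-O-benzyl-3-(4,4,5,5-tetramethyl-1,3,2-dioxaborolan-2-yl)-L-tyrosinate | O=C(OCc1ccccc1)[C@H](Cc1ccc(OCc2ccccc2)c(B2OC(C)(C)C(C)(C)O2)c1)NC(=O)OCc1ccccc1 | intermediate
5 | benzyl N-Cbz-O-benzyl-3-borono-L-tyrosinate | O=C(OCc1ccccc1)[C@H](Cc1ccc(OCc2ccccc2)c(B(O)O)c1)NC(=O)OCc1ccccc1 | intermediate
6 | N-Cbz-L-tyrosine methyl ester | COC(=O)[C@H](Cc1ccc(O)cc1)NC(=O)OCc1ccccc1 | starting material
7 | protected L,L-isodityrosine diester (ring A residue: N-Cbz, benzyl ester, O-benzyl; ring B residue: N-Cbz, methyl ester; ether from the ring B oxygen to C3 of ring A) | COC(=O)[C@H](Cc1ccc(Oc2cc(C[C@@H](C(=O)OCc3ccccc3)NC(=O)OCc3ccccc3)ccc2OCc2ccccc2)cc1)NC(=O)OCc1ccccc1 | intermediate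
8 | (S,S)-bis(N-Cbz amino alcohol) diol of the same diaryl ether | OC[C@H](Cc1ccc(Oc2cc(C[C@@H](CO)NC(=O)OCc3ccccc3)ccc2OCc2ccccc2)cc1)NC(=O)OCc1ccccc1 | intermediate
9 | (S,S)-bis(N-Cbz-α-amino aldehyde) O-benzyl ether (precursor of the key step) | O=C[C@H](Cc1ccc(Oc2cc(C[C@@H](C=O)NC(=O)OCc3ccccc3)ccc2OCc2ccccc2)cc1)NC(=O)OCc1ccccc1 | intermediate
10 | free (S,S)-bis(α-amino aldehyde) with ring A phenol | O=C[C@H](Cc1ccc(Oc2cc(C[C@@H](C=O)N)ccc2O)cc1)N | intermediate (not isolated)
11 | bridged (2S,5S)-2,5-dihydropyrazine (14-membered cyclophane bis-imine) | Oc1ccc2cc1Oc1ccc(cc1)C[C@H]1C=N[C@H](C=N1)C2 | intermediate (not isolated)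
12 | piperazinomycin, (2S,5S) | Oc1ccc2cc1Oc1ccc(cc1)C[C@H]1CN[C@H](CN1)C2 | intermediate
13 | N,N'-di-Boc-piperazinomycin | Oc1ccc2cc1Oc1ccc(cc1)C[C@H]1CN(C(=O)OC(C)(C)C)[C@H](CN1C(=O)OC(C)(C)C)C2 | intermediate
14 | N,N'-di-Boc-piperazinomycin carbaldehyde (CHO on ring A, ortho to OH) | O=Cc1cc2cc(c1O)Oc1ccc(cc1)C[C@H]1CN(C(=O)OC(C)(C)C)[C@H](CN1C(=O)OC(C)(C)C)C2 | intermediate
15 | 2,5,6-triaminopyrimidin-4(3H)-one (bought as its sulfate) | Nc1nc(N)c(N)c(=O)[nH]1 | starting material
16 | (E)-Schiff base of 14 with the 5-amino group of 15 | Nc1nc(N)c(/N=C/c2cc3cc(c2O)Oc2ccc(cc2)C[C@H]2CN(C(=O)OC(C)(C)C)[C@H](CN2C(=O)OC(C)(C)C)C3)c(=O)[nH]1 | intermediate (not isolated)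
17 | N,N'-di-Boc-guanipiperazine A | Nc1nc2nc(-c3cc4cc(c3O)Oc3ccc(cc3)C[C@H]3CN(C(=O)OC(C)(C)C)[C@H](CN3C(=O)OC(C)(C)C)C4)[nH]c2c(=O)[nH]1 | intermediate
18 | guanipiperazine A | Nc1nc2nc(-c3cc4cc(c3O)Oc3ccc(cc3)C[C@H]3CN[C@H](CN3)C4)[nH]c2c(=O)[nH]1 | target

Total step count: 12. Longest linear sequence: 12 steps (1 to 18); 6 and 15 enter as bought.

Steps most likely to fail

Step 8 (Proposed new method). Intermolecular imine formation may outrun ring closure, so that hydrogenation freezes oligomers. The doubly unsaturated bridged ring may form slowly because of strain. If C=N reduction is slow, imine–enamine tautomerisation would erode the configuration at C2 and C5. The fallback uses known chemistry, builds ring C first and closes the cyclophane last at the diaryl ether; it sets out from 1 and comes back at 13. Boc2O/NaOH should give N-Boc-3-iodo-L-tyrosine F1. BnBr with NaOMe in MeOH alkylates the phenoxide in the presence of the carboxylate to N-Boc-O-benzyl-3-iodo-L-tyrosine F2. EDC/HOBt coupling with commercial L-tyrosine methyl ester hydrochloride gives the dipeptide ester F3. HCl in dioxane, then heating the amine with Et3N/AcOH in 2-butanol, closes the cis-diketopiperazine F4. BH3·THF at reflux reduces both lactams to the (2S,5S)-piperazine F5, and Boc2O gives the N,N'-di-Boc piperazine F6. Intramolecular Ullmann etherification (NaH, CuBr·SMe2, pyridine, reflux, high dilution) should close the 14-membered ring to O-benzyl-N,N'-di-Boc-piperazinomycin F7. Hydrogenolysis of the benzyl ether (H2, Pd/C) gives 13.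

Step 11. The Schiff base may not close and dehydrogenate cleanly: air may oxidise the triamine faster than the dihydropurine, ring closure by the weakly nucleophilic 6-amino group may stall, or the carbamates may be lost thermally. The fallback replaces the oxidative annulation by acylation and cyclodehydration (classical Traube sequence); it sets out from 14 and comes back at 17. Pinnick oxidation (NaClO2, NaH2PO4, 2-methyl-2-butene, t-BuOH/H2O) gives the ring A salicylic acid F8. EDC/HOBt coupling with 15 in DMF acylates its 5-amino group to the 5-aroylamino-pyrimidinone F9. Cyclodehydration with aqueous NaOH/EtOH at reflux closes the imidazole ring to 17.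

Step 5. Protodeboronation and oxidation of the hindered ortho-benzyloxy boronic acid may outpace C–O bond formation. The fallback reverses the roles of the partners, so that boron sits on the unhindered ring; it sets out from 5 and comes back at 7. NaBO3·4H2O in THF/H2O oxidises the C–B bond of 5 to benzyl N-Cbz-4-O-benzyl-L-DOPA ester F10. Commercial 4-borono-L-phenylalanine is esterified (SOCl2, MeOH) to methyl 4-borono-L-phenylalaninate F11 and N-protected (Cbz-OSu, NaHCO3) to N-Cbz-4-borono-L-phenylalanine methyl ester F12. Chan–Lam coupling of F10 with F12 (Cu(OAc)2, pyridine, 4 Å MS, CH2Cl2, air, rt) gives 7.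

Further compounds
F1 | step 8 | N-Boc-3-iodo-L-tyrosine | CC(C)(C)OC(=O)N[C@@H](Cc1ccc(O)c(I)c1)C(=O)O
F2 | step 8 | N-Boc-O-benzyl-3-iodo-L-tyrosine | CC(C)(C)OC(=O)N[C@@H](Cc1ccc(OCc2ccccc2)c(I)c1)C(=O)O
F3 | step 8 | N-Boc-O-benzyl-3-iodo-L-tyrosyl-L-tyrosine methyl ester | CC(C)(C)OC(=O)N[C@@H](Cc1ccc(OCc2ccccc2)c(I)c1)C(=O)N[C@@H](Cc1ccc(O)cc1)C(=O)OC
F4 | step 8 | (3S,6S)-3-(4-benzyloxy-3-iodobenzyl)-6-(4-hydroxybenzyl)piperazine-2,5-dione | O=C1N[C@@H](Cc2ccc(O)cc2)C(=O)N[C@H]1Cc1ccc(OCc2ccccc2)c(I)c1
F5 | step 8 | (2S,5S)-2-(4-benzyloxy-3-iodobenzyl)-5-(4-hydroxybenzyl)piperazine | Oc1ccc(C[C@H]2CN[C@@H](Cc3ccc(OCc4ccccc4)c(I)c3)CN2)cc1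
F6 | step 8 | N,N'-di-Boc derivative of F5 | Oc1ccc(C[C@H]2CN(C(=O)OC(C)(C)C)[C@@H](Cc3ccc(OCc4ccccc4)c(I)c3)CN2C(=O)OC(C)(C)C)cc1
F7 | step 8 | O-benzyl-N,N'-di-Boc-piperazinomycin | C(c1ccccc1)Oc1ccc2cc1Oc1ccc(cc1)C[C@H]1CN(C(=O)OC(C)(C)C)[C@H](CN1C(=O)OC(C)(C)C)C2
F8 | step 11 | N,N'-di-Boc-piperazinomycin ring A carboxylic acid (CO2H ortho to OH) | OC(=O)c1cc2cc(c1O)Oc1ccc(cc1)C[C@H]1CN(C(=O)OC(C)(C)C)[C@H](CN1C(=O)OC(C)(C)C)C2
F9 | step 11 | 5-aroylamino-2,6-diaminopyrimidin-4(3H)-one from F8 and 15 | Nc1nc(N)c(NC(=O)c2cc3cc(c2O)Oc2ccc(cc2)C[C@H]2CN(C(=O)OC(C)(C)C)[C@H](CN2C(=O)OC(C)(C)C)C3)c(=O)[nH]1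
F10 | step 5 | benzyl N-Cbz-4-O-benzyl-L-DOPA ester (3-OH free) | O=C(OCc1ccccc1)[C@H](Cc1ccc(OCc2ccccc2)c(O)c1)NC(=O)OCc1ccccc1
F11 | step 5 | methyl 4-borono-L-phenylalaninate | COC(=O)[C@@H](N)Cc1ccc(B(O)O)cc1
F12 | step 5 | N-Cbz-4-borono-L-phenylalanine methyl ester | COC(=O)[C@H](Cc1ccc(B(O)O)cc1)NC(=O)OCc1ccccc1
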